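**Plan**

- Retrosynthesis: first all benzyl groups and both side-chain oxygens are removed in one hydrogenolysis; then the bond between C1 of catechol ring A and its benzylic carbon is cut, giving a ring A phenol with C1–H and 3-methoxyphenylglyoxal; then the biaryl bond (Suzuki–Miyaura); last the C=C of the ring B side chain (Horner–Wadsworth–Emmons).
- Forward: the ring B aldehyde is brominated, olefinated and borylated, then coupled with 2-(benzyloxy)-6-bromophenol to a biaryl with a single free phenol. Its phenoxide is C-hydroxyalkylated at C1 by the glyoxal, and one reduction finishes the synthesis.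
- Enabling feature: in ring A (C1 = chain carbon, C3 and C4 = oxygens, C5 = biaryl carbon) the free C4–OH has both ortho positions occupied (C3–OBn, C5–aryl). Its phenoxide can therefore re-aromatise only after attack through the para carbon C1. Ring B has no free OH and no open position para to oxygen, and the anisole rings do not react under phenoxide conditions.
- Stereochemistry: the target has no stereocentre and its biaryl axis (two ortho substituents) rotates freely. The E-alkene and the racemic carbinol centre are transient and are erased in step 7.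

Key step: step 6

Assumption: 3-methoxyphenylglyoxal is used as its commercial, bench-stable monohydrate (9), and compounds 1, 3 and 6 are catalogue chemicals.

**Route**

Step 1
Reactants: 1 3,4-bis(benzyloxy)benzaldehyde
Product: 2 4,5-bis(benzyloxy)-2-bromobenzaldehyde
Conditions: Br2 (1.1 equiv), NaOAc, AcOH, rt
Reagents that add atoms: bromine BrBr
Why: Electrophilic aromatic bromination should enter para to the 3-benzyloxy group (ortho to the formyl group), as in the bromination of veratraldehyde, and the acetate buffer keeps HBr from cleaving the benzyl ethers.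

Step 2
Reactants: 2 4,5-bis(benzyloxy)-2-bromobenzaldehyde; 3 diethyl (3-methoxybenzyl)phosphonate
Product: 4 1,2-bis(benzyloxy)-4-bromo-5-[(E)-2-(3-methoxyphenyl)ethenyl]benzene
Conditions: KOt-Bu, THF, 0 °C to rt
Reagents that add atoms: none
Why: Horner–Wadsworth–Emmons olefination of the aryl aldehyde with the aryl-stabilised phosphonate anion should give the E-stilbene and leave the aryl bromide untouched; the geometry is not needed later because the alkene is hydrogenated in step 7.

Step 3
Reactants: 4 1,2-bis(benzyloxy)-4-bromo-5-[(E)-2-(3-methoxyphenyl)ethenyl]benzene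
Product: 5 2-{4,5-bis(benzyloxy)-2-[(E)-2-(3-methoxyphenyl)ethenyl]phenyl}-4,4,5,5-tetramethyl-1,3,2-dioxaborolane
Conditions: B2pin2 (1.2 equiv), PdCl2(dppf), KOAc, 1,4-dioxane, 90 °C
Reagents that add atoms: bis(pinacolato)diboron CC1(C)OB(OC1(C)C)B1OC(C)(C)C(C)(C)O1
Why: Miyaura borylation (oxidative addition of zerovalent palladium into the C–Br bond, acetate-assisted transmetalation from the diboron reagent, reductive elimination) should give the arylboronate without touching the stilbene or the benzyl ethers.

Step 4
Reactants: 6 2-(benzyloxy)phenol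
Product: 7 2-(benzyloxy)-6-bromophenol
Conditions: t-BuNH2 (2 equiv), Br2 (1 equiv), toluene, −78 °C to rt
Reagents that add atoms: bromine BrBr
Why: Amine-mediated ortho-bromination of a phenol: N-bromo-tert-butylamine formed in the flask is hydrogen-bonded to the phenolic O–H and should deliver bromine to the only free ortho position, overriding the usual para preference, as known for guaiacol.

Step 5
Reactants: 5 2-{4,5-bis(benzyloxy)-2-[(E)-2-(3-methoxyphenyl)ethenyl]phenyl}-4,4,5,5-tetramethyl-1,3,2-dioxaborolane; 7 2-(benzyloxy)-6-bromophenol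
Product: 8 3,4',5'-tris(benzyloxy)-2'-[(E)-2-(3-methoxyphenyl)ethenyl]biphenyl-2-ol
Conditions: Pd(OAc)2, SPhos, K3PO4, toluene–H2O (10:1), 90 °C
Reagents that add atoms: none
Why: Suzuki–Miyaura coupling with a bulky electron-rich biarylphosphine should join the ortho-substituted arylboronate to the unprotected ortho-bromophenol; the free hydroxyl is tolerated as its phenoxide and becomes the control element of step 6.

Step 6
Reactants: 8 3,4',5'-tris(benzyloxy)-2'-[(E)-2-(3-methoxyphenyl)ethenyl]biphenyl-2-ol; 9 3-methoxyphenylglyoxal monohydrate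
Product: 11 2-hydroxy-2-{4',5,5'-tris(benzyloxy)-6-hydroxy-2'-[(E)-2-(3-methoxyphenyl)ethenyl]biphenyl-3-yl}-1-(3-methoxyphenyl)ethan-1-one (racemic ketol), via cyclohexa-2,5-dienone C-adduct 10 (not isolated)
Conditions: 9 (1.3 equiv), DBU (1.0 equiv), THF, 0 °C to rt, argon
Reagents that add atoms: none
Why: DBU converts the only free phenol (C4–OH of ring A) into its phenoxide, which attacks the aldehyde carbon of the glyoxal through the para carbon C1 to give dienone 10; loss of the C1 proton re-aromatises it to ketol 11, the irreversible step that drains the reversibly formed O-adducts (hemiacetals). The closest known reaction type is the base-mediated para-selective Friedel–Crafts (Lederer–Manasse-type) hydroxyalkylation of 2-alkoxyphenols with glyoxylic acid and of phenols and naphthols with arylglyoxal hydrates. No ring is closed. The new carbinol stereocentre is formed without control (racemic) and is deleted in step 7, as is any ketol transposition. Site selectivity rests on the substitution pattern: both positions ortho to the phenoxide oxygen (C3–OBn, C5–aryl) are blocked, so only attack at C1 can re-aromatise; ring B has no free hydroxyl and no open position para to oxygen; the anisole rings and the stilbene do not react with an aldehyde under basic conditions. The aldehyde carbon of 9 should be attacked in preference to the conjugated, more hindered ketone carbon.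

Step 7
Reactants: 11 2-hydroxy-2-{4',5,5'-tris(benzyloxy)-6-hydroxy-2'-[(E)-2-(3-methoxyphenyl)ethenyl]biphenyl-3-yl}-1-(3-methoxyphenyl)ethan-1-one
Product: 12 5-[2-(3-methoxyphenyl)ethyl]-3-{4,5-dihydroxy-2-[2-(3-methoxyphenyl)ethyl]phenyl}benzene-1,2-diol (isoplagilin)
Conditions: H2 (4 bar), Pd/C, AcOH–EtOAc (1:1), HClO4 (cat.), rt to 40 °C
Reagents that add atoms: none
Why: Catalytic hydrogenation and hydrogenolysis should saturate the stilbene C=C, cleave the three O-benzyl groups and reduce both benzylic C–O functions of the ketol to CH2 (the para-hydroxybenzylic carbinol directly, the aryl ketone via its carbinol under acid promotion), as in the classical conversion of benzoins and deoxybenzoins into bibenzyls; the aryl methyl ethers and the arene rings should not be affected.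

**Compound list**

1 | 3,4-bis(benzyloxy)benzaldehyde | O=Cc1ccc(OCc2ccccc2)c(OCc2ccccc2)c1 | starting material
2 | 4,5-bis(benzyloxy)-2-bromobenzaldehyde | O=Cc1cc(OCc2ccccc2)c(OCc2ccccc2)cc1Br | intermediate
3 | diethyl (3-methoxybenzyl)phosphonate | CCOP(=O)(Cc1cccc(OC)c1)OCC | starting material
4 | 1,2-bis(benzyloxy)-4-bromo-5-[(E)-2-(3-methoxyphenyl)ethenyl]benzene | COc1cccc(/C=C/c2cc(OCc3ccccc3)c(OCc3ccccc3)cc2Br)c1 | intermediate
5 | 2-{4,5-bis(benzyloxy)-2-[(E)-2-(3-methoxyphenyl)ethenyl]phenyl}-4,4,5,5-tetramethyl-1,3,2-dioxaborolane | COc1cccc(/C=C/c2cc(OCc3ccccc3)c(OCc3ccccc3)cc2B4OC(C)(C)C(C)(C)O4)c1 | intermediate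
6 | 2-(benzyloxy)phenol | Oc1ccccc1OCc1ccccc1 | starting material
7 | 2-(benzyloxy)-6-bromophenol | Oc1c(Br)cccc1OCc1ccccc1 | intermediate
8 | 3,4',5'-tris(benzyloxy)-2'-[(E)-2-(3-methoxyphenyl)ethenyl]biphenyl-2-ol | COc1cccc(/C=C/c2cc(OCc3ccccc3)c(OCc3ccccc3)cc2-c2cccc(OCc3ccccc3)c2O)c1 | intermediate
9 | 3-methoxyphenylglyoxal monohydrate, 2,2-dihydroxy-1-(3-methoxyphenyl)ethan-1-one | COc1cccc(C(=O)C(O)O)c1 | starting material
10 | 2-(benzyloxy)-6-{4,5-bis(benzyloxy)-2-[(E)-2-(3-methoxyphenyl)ethenyl]phenyl}-4-[1-hydroxy-2-(3-methoxyphenyl)-2-oxoethyl]cyclohexa-2,5-dien-1-one (stereoisomer mixture, not isolated) | COc1cccc(C(=O)C(O)C2C=C(OCc3ccccc3)C(=O)C(-c3cc(OCc4ccccc4)c(OCc4ccccc4)cc3/C=C/c3cccc(OC)c3)=C2)c1 | intermediate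
11 | 2-hydroxy-2-{4',5,5'-tris(benzyloxy)-6-hydroxy-2'-[(E)-2-(3-methoxyphenyl)ethenyl]biphenyl-3-yl}-1-(3-methoxyphenyl)ethan-1-one (racemic) | COc1cccc(C(=O)C(O)c2cc(OCc3ccccc3)c(O)c(-c3cc(OCc4ccccc4)c(OCc4ccccc4)cc3/C=C/c3cccc(OC)c3)c2)c1 | intermediate
12 | 5-[2-(3-methoxyphenyl)ethyl]-3-{4,5-dihydroxy-2-[2-(3-methoxyphenyl)ethyl]phenyl}benzene-1,2-diol (isoplagilin) | COc1cccc(CCc2cc(O)c(O)c(-c3cc(O)c(O)cc3CCc3cccc(OC)c3)c2)c1 | target

**Totals**

Total step count: 7. Longest linear sequence: 6 steps (steps 1, 2, 3, 5, 6, 7); step 4 is a one-step side branch.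

**Steps most likely to fail**

Step 6. The glyoxal may be consumed by a base-induced internal hydride shift (Cannizzaro-type) faster than the C–C bond forms, reversible O-addition may stall the reaction, or the ketol phenoxide may be oxidised by air. The fallback sets out from 8 and uses halogenation and cross-coupling instead. Phenol-selective para-iodination (I2, morpholine, CH2Cl2–MeOH, 0 °C) should give 3,4',5'-tris(benzyloxy)-5-iodo-2'-[(E)-2-(3-methoxyphenyl)ethenyl]biphenyl-2-ol F1, since the anisole rings and the stilbene are not attacked by this reagent. Sonogashira coupling of F1 with 1-ethynyl-3-methoxybenzene (PdCl2(PPh3)2, CuI, Et3N, THF, 50 °C) forms the same ring A C1–carbon bond and gives the diarylalkyne 3,4',5'-tris(benzyloxy)-5-[(3-methoxyphenyl)ethynyl]-2'-[(E)-2-(3-methoxyphenyl)ethenyl]biphenyl-2-ol F2. Hydrogenation of F2 (H2, Pd/C, EtOAc–MeOH) saturates alkyne and alkene and removes the benzyl groups, coming back to the route at 12.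

Step 7. The deoxygenation may stall at the aryl ketone or its carbinol, or the acid may protonate the stilbene and cyclise it onto ring A before the alkene is saturated. The fallback sets out from 11 and separates the two tasks. Neutral hydrogenation (H2, Pd/C, EtOAc–MeOH, rt) should remove the benzyl groups, saturate the alkene and cleave only the doubly activated ketol C–OH (para-hydroxybenzylic and alpha to the ketone), giving the deoxybenzoin 2-{4',5,5',6-tetrahydroxy-2'-[2-(3-methoxyphenyl)ethyl]biphenyl-3-yl}-1-(3-methoxyphenyl)ethan-1-one F3. Ionic hydrogenation of the remaining aryl ketone (Et3SiH, CF3CO2H, 50 °C), now with no alkene left to cyclise, should then give 12, where the fallback comes back to the route.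

Step 4. Ortho-selectivity may be lost (bromination para to the hydroxyl) or bromination may go too far. The fallback sets out from 6 and uses directed ortho-metalation instead of electrophilic substitution. O-Carbamoylation (NaH, Et2NCOCl, THF) gives 2-(benzyloxy)phenyl N,N-diethylcarbamate F4. Lithiation at the only free position ortho to the carbamate (s-BuLi, TMEDA, THF, −78 °C) gives 2-(benzyloxy)-6-lithiophenyl N,N-diethylcarbamate F5 in the flask, which is quenched with BrCH2CH2Br to 2-(benzyloxy)-6-bromophenyl N,N-diethylcarbamate F6. Hydrolysis of the carbamate (KOH, EtOH–H2O, reflux) comes back to the route at 7.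

**Further compounds**

F1 | step 6 | 3,4',5'-tris(benzyloxy)-5-iodo-2'-[(E)-2-(3-methoxyphenyl)ethenyl]biphenyl-2-ol | COc1cccc(/C=C/c2cc(OCc3ccccc3)c(OCc3ccccc3)cc2-c2cc(I)cc(OCc3ccccc3)c2O)c1
F2 | step 6 | 3,4',5'-tris(benzyloxy)-5-[(3-methoxyphenyl)ethynyl]-2'-[(E)-2-(3-methoxyphenyl)ethenyl]biphenyl-2-ol | COc1cccc(C#Cc2cc(OCc3ccccc3)c(O)c(-c3cc(OCc4ccccc4)c(OCc4ccccc4)cc3/C=C/c3cccc(OC)c3)c2)c1
F3 | step 7 | 2-{4',5,5',6-tetrahydroxy-2'-[2-(3-methoxyphenyl)ethyl]biphenyl-3-yl}-1-(3-methoxyphenyl)ethan-1-one | COc1cccc(C(=O)Cc2cc(O)c(O)c(-c3cc(O)c(O)cc3CCc3cccc(OC)c3)c2)c1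
F4 | step 4 | 2-(benzyloxy)phenyl N,N-diethylcarbamate | CCN(CC)C(=O)Oc1ccccc1OCc1ccccc1
F5 | step 4 | 2-(benzyloxy)-6-lithiophenyl N,N-diethylcarbamate | CCN(CC)C(=O)Oc1c([Li])cccc1OCc1ccccc1
F6 | step 4 | 2-(benzyloxy)-6-bromophenyl N,N-diethylcarbamate | CCN(CC)C(=O)Oc1c(Br)cccc1OCc1ccccc1
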